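## Structural features

The target is a germacranolide: a ten-membered carbocycle (C1–C10) fused through C6 and C7 to a butenolide (O–C12(=O)–C11=C7), so that the tetrasubstituted C7=C11 alkene belongs to both rings. The large ring carries the C1 ketone, the E-trisubstituted C4=C5 alkene (methyl C15 on C4), a secondary methacrylate at C8 and, at C10, a methyl group (C14) and a tertiary acetate; C11 carries the acetoxymethyl carbon C13. The three stereocentres are C6 (R), C8 (S) and C10 (R). None is bonded to another: C6 and C8 flank the sp2 carbon C7, and C8 and C10 are separated by the C9 methylene, with their oxygens syn along the C7–C1 chain. Fragile points are the C6 hydrogen (γ to the lactone carbonyl and allylic, so it can epimerise through the 2-oxidofuran), the two ionisable allylic C–O bonds (C6–O of the lactone, C13–OAc), the methacrylate, the tertiary α-acyloxy ketone, and the medium ring, in which the C1 carbonyl and the C4=C5 alkene can react across the ring under Lewis acids. The real difficulty is twofold: closing a strained ten-membered ring that holds an E alkene without touching C6, and placing two different acyl groups on a primary, a secondary and a tertiary oxygen. The key step uses the 1,4-relation C1(=O)–C2–C3–C4(=C5): C2 and C3 are the two methylenes of a cyclopropanol on C1 and C4 is an alkenyl iodide, so forming the single bond C3–C4 closes the ten-membered ring and reveals the ketone.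

## Logic of the disconnections

28 to 27. The two acetyl C–O bonds at O13 and O10 are cut. The allylic primary acetate and the tertiary α-keto acetate are the most labile groups, so they go on last and together. The forward step must be forcing enough for a tertiary hydroxyl yet leave the methacrylate and C6 alone.

27 to 26. The O–Si bonds at O10 and O13 are cut. Because the C8 oxygen already carries the methacrylate in 26, no selective acylation among three hydroxyls is ever needed. The forward step needs a non-basic fluoride source.

26 to 25. The C3–C4 bond is cut, which opens the ten-membered ring. This gives an open chain with a free cyclopropanol on C1 and an E iodoalkene at C4, with all stereocentres and the alkene geometry already set. A cyclic C8/C10 acetal is avoided: on this syn diol it would force the C10 methyl axial against an acetal substituent, lock C7–C8–C9–C10–C1 in an extended shape, and have to be installed next to a competing 1,2-diol. The forward step must close the ring faster than β-hydride elimination, oligomerisation and allylic ionisation, and must tolerate the methacrylate.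

25 to 24 to 23 to 21. The cyclopropyl O–Si bond, the C8 O–acyl bond and the C4–I bond are cut in turn. The cyclopropanol is freed last from a trimethylsilyl ether that is far more labile than the C10 triethylsilyl and C13 tert-butyldiphenylsilyl ethers. The methacrylate is put on when the C8 hydroxyl is the only free one. Iodine comes from the methylalkyne by syn hydrozirconation, which fixes the geometry mechanistically. The forward step must touch the alkyne before the lactone.

21 to 20 to 19 to 9 + 18. The C7–C8 bond is cut, which divides the molecule into two fragments of similar size. The C8 configuration is not left to the coupling but set afterwards by reagent-controlled reduction of ketone 20, independently of the remote C6 and C10. The forward coupling needs an alkenylchromium that adds without opening the butenolide.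

9 to 8 to 7 to 5 + 6. The cyclopropane bonds C1–C2 and C1–C3 are cut back to a lactone carbonyl. The same ring opening frees the primary alcohol that becomes the C8 aldehyde. The forward step must bring a titanacyclopropane to a hindered carbonyl.

5 to 4 to 2 to 1. The lactone C–O bond and the C8 oxidation level are traced back to the chiral pool. The two carboxyls of 1 are told apart by tying the α-hydroxy acid into a dioxolanone. C10 is never a reacting centre.

18 to 15 + 16 (through 17). The C5–C6 bond and the lactone O–C12 bond are cut. C6 is made last in this fragment by a catalyst-controlled alkynylation, after all strongly basic steps, so its acidic hydrogen never meets an enolate base. The forward step needs the E geometry of 15 (aldehyde cis to the ester) and Re-face addition.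

15 to 14 to 13 to 11 + 12, and 11 to 10. The C7–C11 bond is cut by a crossed Claisen disconnection, the triflate by enol sulfonylation, and the silyl ether by O–Si cleavage. The forward triflation must place the triflate trans to the ester.

## Other disconnections considered

Alternative 1: The cut is C6–C7 together with the lactone O–C12 bond. In the forward step CrCl2 (divalent chromium) would turn a C13 allylic bromide into an allylchromium that adds through C7 to a C6 aldehyde, and the alkoxide would close the lactone to give A1. In its favour, one operation forms the ring, the lactone and two stereocentres through an ordered six-membered transition state. Intramolecular allylchromium closures of ten-membered α-methylene lactones also have closer precedent than the chosen ring closure, and on that point this alternative is the better. Against it here, the C7 stereocentre made in A1 is destroyed again when the exocyclic alkene is moved into the ring. The transposition must oxidise C13 in a molecule that also holds the C4=C5 alkene and a tertiary acetate. C6 would be set relative to the remote C8 and C10 by the macrocyclic transition state rather than by a reagent. In step economy it needs about five operations after ring closure (transposition, acetate installation, desilylation, methacryloylation) against two in the chosen plan; the way to the open-chain precursor of A1 is of comparable length.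

Alternative 2: The cut is the transannular C1–C5 bond of a hydroazulene. In the forward step Pb(OAc)4 (tetravalent lead) would oxidise a tertiary C1 alcohol bearing a γ-stannyl group at C4, breaking C1–C5 and C4–Sn to give the C1 ketone and the E alkene of A2. In its favour, the ten-membered ring arises by ring expansion, so there is no entropic cost of end-to-end closure, and on certainty of ring formation this alternative is the better. Alkene geometry follows from a stereospecific fragmentation, which makes it the equal of the chosen plan, where geometry is fixed in the iodide. Against it here, A2 has a C6 ketone and a C7 methylene and no lactone. The butenolide with its tetrasubstituted alkene and C13 would have to be built on a medium ring with two ketones, and C6 would be set late under macrocyclic control. The bicyclic precursor needs stereocentres at C1, C4 and C5 that vanish in the product. A methoxymethyl ether on the tertiary C10 oxygen would need strong acid for removal, in a ring prone to transannular reactions. After the key step it is clearly longer than the chosen plan.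

Alternative 3: The cut is C7–C8. In the forward step NiCl2/CrCl2 (catalytic nickel with divalent chromium) would couple a C7 enol triflate of the tetronate with a C8 aldehyde in the ring-closing step to give A3. In its favour, Ni/Cr-mediated alkenyl–aldehyde closures of medium rings are better precedented than the chosen closure, and it is named here as the better on that point. A3 is three operations from the target, about the equal of the chosen plan's two. Against it here, the C8 configuration would be made in the ring closure under macrocyclic control and could be corrected only by oxidation and reduction on the sensitive macrocycle. The allylic C13 acetate would be exposed to low-valent nickel and chromium. The open-chain precursor of A3 needs the C3–C4 bond made first, in the presence of the reactive triflate. The chosen plan forms the same C7–C8 bond between two fragments, where the C8 configuration can be set on an open chain. The ring closure of this alternative is kept as the fallback for step 18.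

Key step: step 18

Remark on the chemistry: precursor 25 and macrocycle 26 carry 6R, 8S, 10R and the 4E alkene exactly as the target does (checked centre by centre by CIP priorities), so no descriptor needed correction; only the protecting groups differ from a C8/C10 acetonide with 13-OTBS (8-O-methacryloyl, 10-OTES, 13-OTBDPS are used), and methyl 3-hydroxypropanoate, methyl 2,2-dimethoxyacetate and propyne are taken as commercial.

## Steps

Step 1
Reactants: 1 (R)-citramalic acid
Product: 2 2-[(4R)-2,2,4-trimethyl-5-oxo-1,3-dioxolan-4-yl]acetic acid
Conditions: 2,2-dimethoxypropane, TsOH·H2O (cat.), CH2Cl2, rt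
Reagents that add atoms: 2,2-dimethoxypropane, COC(C)(C)OC
Why: Acid-catalysed acetalisation should tie the tertiary hydroxyl and the adjacent carboxyl into the five-membered dioxolanone (favoured over the six-membered alternative), leaving only the CH2CO2H group free; the C10 stereocentre comes from 1 and is not touched.

Step 2
Reactants: 2 2-[(4R)-2,2,4-trimethyl-5-oxo-1,3-dioxolan-4-yl]acetic acid
Product: 4 (3R)-3-hydroxy-3-methyloxolan-2-one, via hydroxyethyl dioxolanone 3 (not isolated)
Conditions: BH3·SMe2, THF, 0 °C to rt; MeOH; then TsOH (cat.), CH2Cl2, rt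
Reagents that add atoms: none
Why: Borane should reduce the free carboxylic acid chemoselectively in the presence of the dioxolanone, and acid-catalysed translactonisation of the resulting primary alcohol onto the activated ester should then give the five-membered lactone with loss of acetone; C10 is not involved.

Step 3
Reactants: 4 (3R)-3-hydroxy-3-methyloxolan-2-one
Product: 5 (3R)-3-methyl-3-[(triethylsilyl)oxy]oxolan-2-one
Conditions: Et3SiOTf, 2,6-lutidine, CH2Cl2, 0 °C
Reagents that add atoms: triethylsilyl trifluoromethanesulfonate, CC[Si](CC)(CC)OS(=O)(=O)C(F)(F)F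
Why: A silyl triflate with a hindered pyridine base is the standard way to silylate a tertiary α-hydroxy lactone; the triethylsilyl ether is stable to Grignard reagents and stays on O10 until step 19.

Step 4
Reactants: 5 (3R)-3-methyl-3-[(triethylsilyl)oxy]oxolan-2-one; 6 ethylmagnesium bromide
Product: 7 1-[(2R)-4-hydroxy-2-[(triethylsilyl)oxy]butan-2-yl]cyclopropan-1-ol
Conditions: EtMgBr (3.2 equiv, slow addition), Ti(OiPr)4 (0.3 equiv), THF, 0 °C to rt
Reagents that add atoms: none
Why: In the Kulinkovich reaction the titanacyclopropane formed from two ethyl groups should act as a 1,2-dianion on the lactone carbonyl, giving the C1 cyclopropanol (C2 and C3 from 6) and freeing the C8 primary alcohol in the same ring opening; lactones are among the more reactive substrates and the quaternary C10 is a spectator.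

Step 5
Reactants: 7 1-[(2R)-4-hydroxy-2-[(triethylsilyl)oxy]butan-2-yl]cyclopropan-1-ol
Product: 8 {(3R)-3-[(triethylsilyl)oxy]-3-{1-[(trimethylsilyl)oxy]cyclopropyl}butoxy}(trimethyl)silane
Conditions: Me3SiCl, imidazole, CH2Cl2, 0 °C to rt
Reagents that add atoms: chlorotrimethylsilane, C[Si](C)(C)Cl
Why: Silylation of both free hydroxyls under buffered conditions should not open the cyclopropanol; the small trimethylsilyl group goes onto the tertiary cyclopropanol readily and will later be removable in the presence of the C10 triethylsilyl ether.

Step 6
Reactants: 8 {(3R)-3-[(triethylsilyl)oxy]-3-{1-[(trimethylsilyl)oxy]cyclopropyl}butoxy}(trimethyl)silane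
Product: 9 (3R)-3-[(triethylsilyl)oxy]-3-{1-[(trimethylsilyl)oxy]cyclopropyl}butanal
Conditions: (COCl)2, DMSO, CH2Cl2, −78 to −40 °C; Et3N, to 0 °C
Reagents that add atoms: none
Why: Under Swern conditions a primary trimethylsilyl ether is cleaved by the chlorosulfonium salt and oxidised directly to the aldehyde, whereas the two tertiary silyl ethers are too hindered to react; this gives the C8 aldehyde with the cyclopropanol still masked, so no lactol can form.

Step 7
Reactants: 10 methyl 3-hydroxypropanoate
Product: 11 methyl 3-[(tert-butyldiphenylsilyl)oxy]propanoate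
Conditions: t-BuPh2SiCl, imidazole, CH2Cl2, rt
Reagents that add atoms: tert-butyl(chloro)diphenylsilane, CC(C)(C)[Si](Cl)(c1ccccc1)c1ccccc1
Why: Routine silylation of a primary alcohol; the acid-stable tert-butyldiphenylsilyl ether on the future O13 survives the acetal hydrolysis of step 10 and, unlike an acetate, cannot ionise under palladium in step 18.

Step 8
Reactants: 11 methyl 3-[(tert-butyldiphenylsilyl)oxy]propanoate; 12 methyl 2,2-dimethoxyacetate
Product: 13 methyl 2-{[(tert-butyldiphenylsilyl)oxy]methyl}-4,4-dimethoxy-3-oxobutanoate (racemic at C11, enolisable)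
Conditions: LiN(iPr)2 (2.1 equiv), THF, −78 °C; then 12; sat. NH4Cl at −78 °C
Reagents that add atoms: none
Why: Crossed Claisen condensation of the ester enolate with a non-enolisable, activated ester should form C7–C11; at −78 °C neither the β-silyloxy enolate nor the product enolate should eliminate silanolate, and the cold quench keeps it so.

Step 9
Reactants: 13 methyl 2-{[(tert-butyldiphenylsilyl)oxy]methyl}-4,4-dimethoxy-3-oxobutanoate
Product: 14 methyl (2E)-2-{[(tert-butyldiphenylsilyl)oxy]methyl}-4,4-dimethoxy-3-{[(trifluoromethyl)sulfonyl]oxy}but-2-enoate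
Conditions: Tf2O, aq. Me4NOH, toluene, 0 °C
Reagents that add atoms: trifluoromethanesulfonic anhydride, O=S(=O)(OS(=O)(=O)C(F)(F)F)C(F)(F)F
Why: Stereoselective enol triflation of a β-keto ester: with a non-coordinating tetraalkylammonium counter-ion the enolate is not chelated and adopts the dipole-minimised form with the enolate oxygen anti to the ester carbonyl, so the triflate is placed trans to CO2Me and the acetal carbon (C6) cis to it, as lactone formation in step 11 requires.

Step 10
Reactants: 14 methyl (2E)-2-{[(tert-butyldiphenylsilyl)oxy]methyl}-4,4-dimethoxy-3-{[(trifluoromethyl)sulfonyl]oxy}but-2-enoate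
Product: 15 methyl (2E)-2-{[(tert-butyldiphenylsilyl)oxy]methyl}-4-oxo-3-{[(trifluoromethyl)sulfonyl]oxy}but-2-enoate
Conditions: CF3CO2H, H2O, CH2Cl2, 0 °C
Reagents that add atoms: water, O
Why: Acid hydrolysis of the dimethyl acetal frees the C6 aldehyde; the enol triflate and the tert-butyldiphenylsilyl ether are stable to aqueous acid, and with a methyl ester there is no ring–chain tautomerism to a pseudo-acid.

Step 11
Reactants: 15 methyl (2E)-2-{[(tert-butyldiphenylsilyl)oxy]methyl}-4-oxo-3-{[(trifluoromethyl)sulfonyl]oxy}but-2-enoate; 16 propyne
Product: 18 (2R)-4-{[(tert-butyldiphenylsilyl)oxy]methyl}-5-oxo-2-(prop-1-yn-1-yl)-2,5-dihydrofuran-3-yl trifluoromethanesulfonate, via hydroxy ester 17 (not isolated)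
Conditions: propyne, Me2Zn, (R,R)-ProPhenol (20 mol%), Ph3PO, toluene, 0 °C; then rt
Reagents that add atoms: none
Why: Catalytic enantioselective addition of an alkynylzinc to an α,β-unsaturated aldehyde sets C6, addition to the Re face giving 6R; the ligand antipode is the one that delivers this face (to be confirmed by Mosher analysis, the other enantiomer being equally available), and the zinc alkoxide of 17 should close onto the cis methyl ester to give the butenolide without any strong base ever meeting the C6 hydrogen.

Step 12
Reactants: 9 (3R)-3-[(triethylsilyl)oxy]-3-{1-[(trimethylsilyl)oxy]cyclopropyl}butanal; 18 (2R)-4-{[(tert-butyldiphenylsilyl)oxy]methyl}-5-oxo-2-(prop-1-yn-1-yl)-2,5-dihydrofuran-3-yl trifluoromethanesulfonate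
Product: 19 C7–C8 coupled carbinol, both C8 epimers (butenolide with 6R propynyl, 13-OTBDPS, and on C7 the chain CH(OH)–CH2–C(CH3)(OTES)–[1-(OTMS)cyclopropyl], 10R)
Conditions: CrCl2 (5 equiv), NiCl2 (2 mol%), DMF, rt
Reagents that add atoms: none
Why: Nozaki–Hiyama–Kishi coupling: zerovalent nickel inserts into the activated enol triflate, transmetallation gives an alkenylchromium that adds only to the aldehyde under neutral conditions, tolerating the lactone, the alkyne and all silyl ethers; the new C8 centre is expected as a mixture and is corrected in steps 13 and 14.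

Step 13
Reactants: 19 C7–C8 coupled carbinol, both C8 epimers
Product: 20 C8 ketone (butenolide with 6R propynyl, 13-OTBDPS, and on C7 the chain C(=O)–CH2–C(CH3)(OTES)–[1-(OTMS)cyclopropyl], 10R)
Conditions: Dess–Martin periodinane, NaHCO3, CH2Cl2, 0 °C to rt
Reagents that add atoms: none
Why: Buffered Dess–Martin oxidation converts both epimers into one ketone under neutral conditions that should leave the silyl ethers, the β-silyloxy ketone and C6 untouched.

Step 14
Reactants: 20 C8 ketone
Product: 21 (8S)-carbinol (butenolide with 6R propynyl, 13-OTBDPS, and on C7 the chain (S)-CH(OH)–CH2–C(CH3)(OTES)–[1-(OTMS)cyclopropyl], 10R)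
Conditions: (R)-2-methyl-CBS-oxazaborolidine (0.5 equiv), catecholborane, toluene/CH2Cl2, −78 °C
Reagents that add atoms: none
Why: Corey–Bakshi–Shibata reduction: the fully substituted alkenyl carbon C7 is the large group and the C9 methylene the small one, so the (R)-catalyst should deliver hydride to give 8S (the mirror image of the acetophenone case with the (S)-catalyst); catecholborane at −78 °C reduces the ketone 1,2 and does not hydroborate the alkyne or touch the lactone.

Step 15
Reactants: 21 (8S)-carbinol
Product: 23 (E)-iodoalkene (as 21, with the C6 substituent now (1E)-2-iodoprop-1-en-1-yl), via alkenylzirconocene 22 (not isolated)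
Conditions: Cp2Zr(H)Cl (2.5 equiv), THF, rt; then I2, 0 °C
Reagents that add atoms: iodine, II
Why: Hydrozirconation adds Zr–H syn across the methylalkyne and, under equilibration with excess hydride, places zirconium on the less hindered methyl-bearing C4 away from the branched C6; iodinolysis with retention gives the 2-iodoalkene with iodine trans to C6, and alkynes insert much faster than a lactone is reduced (one equivalent of hydride is used up by the C8 hydroxyl).

Step 16
Reactants: 23 (E)-iodoalkene
Product: 24 8-O-methacrylate of 23
Conditions: methacrylic anhydride, Et3N, DMAP (cat.), CH2Cl2, 0 °C to rt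
Reagents that add atoms: methacrylic anhydride, C=C(C)C(=O)OC(=O)C(C)=C
Why: DMAP-catalysed acylation of the only free hydroxyl puts the methacrylate on C8 with no selectivity question; the configuration at C8 is retained because the C–O bond is not broken.

Step 17
Reactants: 24 8-O-methacrylate of 23
Product: 25 cyclisation precursor (C1 cyclopropanol, 10-OTES, 8-O-methacryloyl, 13-OTBDPS butenolide, (E)-C4 iodoalkene)
Conditions: HF·pyridine, pyridine, THF, 0 °C
Reagents that add atoms: none
Why: Buffered fluoride removes a trimethylsilyl ether far faster than a tertiary triethylsilyl or a primary tert-butyldiphenylsilyl ether, so only the cyclopropanol is freed; the medium is not basic, which spares the methacrylate and the C6 hydrogen.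

Step 18
Reactants: 25 cyclisation precursor
Product: 26 ten-membered germacranolide core (6R,8S,10R,4E; 1-oxo, 8-O-methacryloyl, 10-OTES, 13-OTBDPS)
Conditions: Pd(OAc)2 (10 mol%), XPhos (20 mol%), Cs2CO3 (2 equiv), toluene, 80 °C, 2 mM, slow addition of 25
Reagents that add atoms: none
Why: Proposed new method: Zerovalent palladium (from Pd(OAc)2 and XPhos) should add oxidatively to the C4–I bond with retention of the E geometry, the carbonate then turns the cyclopropanol into a palladium alkoxide, and strain-driven β-carbon elimination opens the three-membered ring to an alkyl(alkenyl)palladium homoenolate whose reductive elimination forms C3–C4 and frees the C1 ketone. The closest known reaction is the intermolecular ring-opening cross-coupling of cyclopropanols with aryl and alkenyl halides under these conditions; what is new is that alkoxide exchange and reductive elimination here pass through ten- and eleven-membered palladacycles. The ten-membered carbocycle is closed end to end by C(sp3)–C(sp2) reductive elimination from the eleven-membered palladacycle, at high dilution with slow addition so that ring closure can outrun oligomerisation. No stereocentre is formed: C6, C8 and C10 come unchanged from 25 and the alkene geometry is that of the iodide. The two cyclopropane methylenes are equivalent, so the opening is regiochemically unambiguous. Reductive elimination must be faster than β-hydride elimination to the vinyl ketone, which the bulky biarylphosphine is chosen to secure, and the base must leave the acidic C6 hydrogen alone, for which an insoluble carbonate in toluene is the mildest base known to serve this coupling. The substrate helps in three ways: O10 is silylated (no α-ketol or diol chemistry), O13 is a silyl ether that cannot ionise, and the methacrylate could reach the alkenylpalladium only through a nine-membered Heck transition state.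

Step 19
Reactants: 26 ten-membered germacranolide core
Product: 27 (6R,8S,10R,4E)-10,13-dihydroxy-8-methacryloyloxy-1-oxogermacra-4,7(11)-dien-12,6-olide
Conditions: HF·pyridine (excess), THF, 0 °C to rt
Reagents that add atoms: none
Why: Fluoride-mediated cleavage of both silyl ethers in one operation under mildly acidic, non-basic conditions, which avoids acyl migration, epimerisation at C6 and Lewis-acid-induced transannular reactions.

Step 20
Reactants: 27 (6R,8S,10R,4E)-10,13-dihydroxy-8-methacryloyloxy-1-oxogermacra-4,7(11)-dien-12,6-olide
Product: 28 target CNP0115165.1, (6R,8S,10R,4E)-10,13-diacetoxy-8-methacryloyloxy-1-oxogermacra-4,7(11)-dien-12,6-olide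
Conditions: Ac2O, DMAP, Et3N, CH2Cl2, rt to 35 °C
Reagents that add atoms: acetic anhydride, CC(=O)OC(C)=O
Why: DMAP-catalysed acetylation acylates the primary hydroxyl at once and, with excess reagent, the tertiary one as well (the reaction type that makes tertiary acetates accessible), with no Lewis acid that could trigger a transannular reaction; the tetrasubstituted C7=C11 alkene should be too hindered for attack by DMAP at C7.

## Compound list

1 | (R)-citramalic acid | OC(=O)C[C@@](C)(O)C(=O)O | starting material
2 | 2-[(4R)-2,2,4-trimethyl-5-oxo-1,3-dioxolan-4-yl]acetic acid | OC(=O)C[C@@]1(C)OC(C)(C)OC1=O | intermediate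
3 | (5R)-5-(2-hydroxyethyl)-2,2,5-trimethyl-1,3-dioxolan-4-one | OCC[C@@]1(C)OC(C)(C)OC1=O | intermediate (not isolated)
4 | (3R)-3-hydroxy-3-methyloxolan-2-one | O=C1OCC[C@@]1(C)O | intermediate
5 | (3R)-3-methyl-3-[(triethylsilyl)oxy]oxolan-2-one | O=C1OCC[C@@]1(C)O[Si](CC)(CC)CC | intermediate
6 | ethylmagnesium bromide | CC[Mg]Br | starting material
7 | 1-[(2R)-4-hydroxy-2-[(triethylsilyl)oxy]butan-2-yl]cyclopropan-1-ol | OC1(CC1)[C@](C)(O[Si](CC)(CC)CC)CCO | intermediate
8 | {(3R)-3-[(triethylsilyl)oxy]-3-{1-[(trimethylsilyl)oxy]cyclopropyl}butoxy}(trimethyl)silane | C[Si](C)(C)OCC[C@@](C)(O[Si](CC)(CC)CC)C1(O[Si](C)(C)C)CC1 | intermediate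
9 | (3R)-3-[(triethylsilyl)oxy]-3-{1-[(trimethylsilyl)oxy]cyclopropyl}butanal | O=CC[C@@](C)(O[Si](CC)(CC)CC)C1(O[Si](C)(C)C)CC1 | intermediate
10 | methyl 3-hydroxypropanoate | COC(=O)CCO | starting material
11 | methyl 3-[(tert-butyldiphenylsilyl)oxy]propanoate | COC(=O)CCO[Si](c1ccccc1)(c1ccccc1)C(C)(C)C | intermediate
12 | methyl 2,2-dimethoxyacetate | COC(OC)C(=O)OC | starting material
13 | methyl 2-{[(tert-butyldiphenylsilyl)oxy]methyl}-4,4-dimethoxy-3-oxobutanoate (racemic, enolisable) | COC(=O)C(CO[Si](c1ccccc1)(c1ccccc1)C(C)(C)C)C(=O)C(OC)OC | intermediate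
14 | methyl (2E)-2-{[(tert-butyldiphenylsilyl)oxy]methyl}-4,4-dimethoxy-3-{[(trifluoromethyl)sulfonyl]oxy}but-2-enoate | COC(=O)/C(CO[Si](c1ccccc1)(c1ccccc1)C(C)(C)C)=C(/OS(=O)(=O)C(F)(F)F)C(OC)OC | intermediate
15 | methyl (2E)-2-{[(tert-butyldiphenylsilyl)oxy]methyl}-4-oxo-3-{[(trifluoromethyl)sulfonyl]oxy}but-2-enoate | COC(=O)/C(CO[Si](c1ccccc1)(c1ccccc1)C(C)(C)C)=C(/OS(=O)(=O)C(F)(F)F)C=O | intermediate
16 | propyne | CC#C | starting material
17 | methyl (2E,4R)-2-{[(tert-butyldiphenylsilyl)oxy]methyl}-4-hydroxy-3-{[(trifluoromethyl)sulfonyl]oxy}hept-2-en-5-ynoate | COC(=O)/C(CO[Si](c1ccccc1)(c1ccccc1)C(C)(C)C)=C(/OS(=O)(=O)C(F)(F)F)[C@H](O)C#CC | intermediate (not isolated)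
18 | (2R)-4-{[(tert-butyldiphenylsilyl)oxy]methyl}-5-oxo-2-(prop-1-yn-1-yl)-2,5-dihydrofuran-3-yl trifluoromethanesulfonate | CC#C[C@H]1OC(=O)C(CO[Si](c2ccccc2)(c2ccccc2)C(C)(C)C)=C1OS(=O)(=O)C(F)(F)F | intermediate
19 | (5R)-3-{[(tert-butyldiphenylsilyl)oxy]methyl}-4-{(3R)-1-hydroxy-3-[(triethylsilyl)oxy]-3-{1-[(trimethylsilyl)oxy]cyclopropyl}butyl}-5-(prop-1-yn-1-yl)furan-2(5H)-one, both epimers at the carbinol carbon C8 | CC#C[C@H]1OC(=O)C(CO[Si](c2ccccc2)(c2ccccc2)C(C)(C)C)=C1C(O)C[C@@](C)(O[Si](CC)(CC)CC)C3(O[Si](C)(C)C)CC3 | intermediate
20 | (5R)-3-{[(tert-butyldiphenylsilyl)oxy]methyl}-5-(prop-1-yn-1-yl)-4-{(3R)-3-[(triethylsilyl)oxy]-3-{1-[(trimethylsilyl)oxy]cyclopropyl}butanoyl}furan-2(5H)-one | CC#C[C@H]1OC(=O)C(CO[Si](c2ccccc2)(c2ccccc2)C(C)(C)C)=C1C(=O)C[C@@](C)(O[Si](CC)(CC)CC)C3(O[Si](C)(C)C)CC3 | intermediate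
21 | (5R)-3-{[(tert-butyldiphenylsilyl)oxy]methyl}-4-{(1S,3R)-1-hydroxy-3-[(triethylsilyl)oxy]-3-{1-[(trimethylsilyl)oxy]cyclopropyl}butyl}-5-(prop-1-yn-1-yl)furan-2(5H)-one | CC#C[C@H]1OC(=O)C(CO[Si](c2ccccc2)(c2ccccc2)C(C)(C)C)=C1[C@@H](O)C[C@@](C)(O[Si](CC)(CC)CC)C3(O[Si](C)(C)C)CC3 | intermediate
22 | C4 alkenylzirconocene chloride of 21 with the C8 oxygen as zirconocene chloride alkoxide (cyclopentadienyl rings drawn σ-bonded) | C/C(=C\[C@H]1OC(=O)C(CO[Si](c2ccccc2)(c2ccccc2)C(C)(C)C)=C1[C@@H](O[Zr](Cl)(C4C=CC=C4)C5C=CC=C5)C[C@@](C)(O[Si](CC)(CC)CC)C3(O[Si](C)(C)C)CC3)[Zr](Cl)(C6C=CC=C6)C7C=CC=C7 | intermediate (not isolated)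
23 | (5R)-3-{[(tert-butyldiphenylsilyl)oxy]methyl}-4-{(1S,3R)-1-hydroxy-3-[(triethylsilyl)oxy]-3-{1-[(trimethylsilyl)oxy]cyclopropyl}butyl}-5-[(1E)-2-iodoprop-1-en-1-yl]furan-2(5H)-one | I/C(C)=C/[C@H]1OC(=O)C(CO[Si](c2ccccc2)(c2ccccc2)C(C)(C)C)=C1[C@@H](O)C[C@@](C)(O[Si](CC)(CC)CC)C3(O[Si](C)(C)C)CC3 | intermediate
24 | 8-O-(2-methylprop-2-enoyl) ester of 23 | I/C(C)=C/[C@H]1OC(=O)C(CO[Si](c2ccccc2)(c2ccccc2)C(C)(C)C)=C1[C@@H](OC(=O)C(C)=C)C[C@@](C)(O[Si](CC)(CC)CC)C3(O[Si](C)(C)C)CC3 | intermediate
25 | cyclisation precursor: as 24 with the free 1-hydroxycyclopropyl group (C1 cyclopropanol, 10-OTES, 8-O-methacryloyl, 13-OTBDPS, (E)-C4 iodoalkene) | I/C(C)=C/[C@H]1OC(=O)C(CO[Si](c2ccccc2)(c2ccccc2)C(C)(C)C)=C1[C@@H](OC(=O)C(C)=C)C[C@@](C)(O[Si](CC)(CC)CC)C3(O)CC3 | intermediate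
26 | (6R,8S,10R,4E)-13-[(tert-butyldiphenylsilyl)oxy]-8-methacryloyloxy-1-oxo-10-[(triethylsilyl)oxy]germacra-4,7(11)-dien-12,6-olide | C=C(C)C(=O)O[C@H]1C[C@@](C)(O[Si](CC)(CC)CC)C(=O)CC/C(C)=C/[C@H]2OC(=O)C(CO[Si](c3ccccc3)(c3ccccc3)C(C)(C)C)=C12 | intermediate
27 | (6R,8S,10R,4E)-10,13-dihydroxy-8-methacryloyloxy-1-oxogermacra-4,7(11)-dien-12,6-olide | C=C(C)C(=O)O[C@H]1C[C@@](C)(O)C(=O)CC/C(C)=C/[C@H]2OC(=O)C(CO)=C12 | intermediate
28 | CNP0115165.1, (6R,8S,10R,4E)-10,13-diacetoxy-8-methacryloyloxy-1-oxogermacra-4,7(11)-dien-12,6-olide | C=C(C)C(=O)O[C@H]1C[C@@](C)(OC(C)=O)C(=O)CC/C(C)=C/[C@H]2OC(=O)C(COC(C)=O)=C12 | target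

## Step count and least certain steps

Total: 20 steps. Longest linear sequence: 15 steps (steps 1–6, then 12–20, from (R)-citramalic acid); the other branch (steps 7–11) has 5 steps before the coupling.

Step 18 (key step). What may go wrong: intermolecular coupling to oligomers may outrun ring closure, because both the alkoxide exchange and the reductive elimination must pass through medium-ring palladacycles. Further risks are β-hydride elimination from the homoenolate to the vinyl ketone with loss of iodide, epimerisation at C6 by the carbonate at 80 °C, ionisation of the allylic C6–O or C8–O ester bonds by zerovalent palladium, and Heck-type capture of the alkenylpalladium by the methacrylate. Fallback (the two carbon–carbon bond formations change places; sets out from 18 and 7, returns at 26): 18 is hydrozirconated and iodinated as in step 15 to the iodoalkenyl triflate F1. F1 and cyclopropanol 7 are joined by the intermolecular ring-opening coupling (Pd(OAc)2, XPhos, Cs2CO3, toluene, 60–80 °C), where the reaction is established and the C–I bond is expected to react before the triflate, to give the hydroxy ketone F2. Dess–Martin oxidation of the primary alcohol gives the keto aldehyde F3. An intramolecular Nozaki–Hiyama–Kishi reaction (CrCl2, catalytic NiCl2, DMF, high dilution) closes the ring at C7–C8 to the macrocyclic carbinols F4. Oxidation to the dione F5 and reduction of the conjugated C8 ketone with (R)-2-methyl-CBS-oxazaborolidine and catecholborane give the 8S carbinol F6, whose methacryloylation under the conditions of step 16 gives 26.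

Step 11. What may go wrong: poor facial selectivity, because the aldehyde is flanked by a triflyloxy group and a cis ester that can chelate zinc; and erosion of the C6 configuration by enolisation of 18 under the zinc alkoxide. Fallback (resolution in place of asymmetric catalysis; sets out from 15, returns at 18): addition of 1-propynylmagnesium bromide to 15 (THF, −78 °C) with spontaneous lactonisation gives the racemic triflate F7, and preparative chromatography on a chiral stationary phase gives 18.

Step 12. What may go wrong: slow oxidative addition and transmetallation at the hindered, tetrasubstituted enol triflate; or β-elimination of the alkenylchromium with opening of the lactone to an allenoate. Fallback (acylation of an alkenylstannane in place of carbonyl addition; sets out from 18 and 9, returns at 20): 18 is converted with Me3SnSnMe3, Pd(PPh3)4 and LiCl (THF, 60 °C) into the alkenylstannane F8. Aldehyde 9 is oxidised under buffered Pinnick conditions (NaClO2, NaH2PO4, 2-methylbut-2-ene) to the acid F9, which 1-chloro-N,N,2-trimethylprop-1-en-1-amine turns into the acid chloride F10. Stille acylation of F8 with F10 (Pd2(dba)3, tri(2-furyl)phosphine, toluene) gives ketone 20 directly.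

Step 15. What may go wrong: competing reduction of the lactone by the zirconium hydride if the hindered alkyne inserts slowly, or incomplete regiocontrol. Fallback (silicon in place of zirconium; sets out from 21, returns at 23): platinum-catalysed syn hydrosilylation of 21 (PtCl2, XPhos, Et3SiH, THF, 50 °C), which places silicon on the carbon remote from the oxygenated C6, gives the vinylsilane F11. Iododesilylation with retention (N-iodosuccinimide, 2,6-lutidine, (CF3)2CHOH, 0 °C) gives 23.

Step 4. What may go wrong: slow insertion of the hindered, α-quaternary lactone carbonyl into the titanacyclopropane, so that the reagent is consumed unproductively. Fallback (cyclopropanation of an enol ether in place of the Kulinkovich reaction; sets out from 5, returns at 8): MeLi (1 equiv, THF, −78 °C) opens 5 to the hydroxy methyl ketone F12. Me3SiOTf and Et3N silylate the primary hydroxyl and convert the ketone, which can enolise only toward its methyl group, into the silyl enol ether F13. Simmons–Smith cyclopropanation (Et2Zn, CH2I2, CH2Cl2, 0 °C) gives 8.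

## Further compounds

F1 | step 18 | (2R)-4-{[(tert-butyldiphenylsilyl)oxy]methyl}-2-[(1E)-2-iodoprop-1-en-1-yl]-5-oxo-2,5-dihydrofuran-3-yl trifluoromethanesulfonate | I/C(C)=C/[C@H]1OC(=O)C(CO[Si](c2ccccc2)(c2ccccc2)C(C)(C)C)=C1OS(=O)(=O)C(F)(F)F
F2 | step 18 | open-chain hydroxy ketone (C3–C4 joined; C1 ketone, 10-OTES, primary C8 hydroxyl, C7 triflate) | OCC[C@@](C)(O[Si](CC)(CC)CC)C(=O)CC/C(C)=C/[C@H]1OC(=O)C(CO[Si](c2ccccc2)(c2ccccc2)C(C)(C)C)=C1OS(=O)(=O)C(F)(F)F
F3 | step 18 | open-chain keto aldehyde (C8 aldehyde, C7 triflate) | O=CC[C@@](C)(O[Si](CC)(CC)CC)C(=O)CC/C(C)=C/[C@H]1OC(=O)C(CO[Si](c2ccccc2)(c2ccccc2)C(C)(C)C)=C1OS(=O)(=O)C(F)(F)F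
F4 | step 18 | macrocyclic C8 carbinols, both epimers (10-OTES, 13-OTBDPS) | OC1C[C@@](C)(O[Si](CC)(CC)CC)C(=O)CC/C(C)=C/[C@H]2OC(=O)C(CO[Si](c3ccccc3)(c3ccccc3)C(C)(C)C)=C12
F5 | step 18 | macrocyclic 1,8-dione (10-OTES, 13-OTBDPS) | O=C1C[C@@](C)(O[Si](CC)(CC)CC)C(=O)CC/C(C)=C/[C@H]2OC(=O)C(CO[Si](c3ccccc3)(c3ccccc3)C(C)(C)C)=C12
F6 | step 18 | macrocyclic (8S)-carbinol (10-OTES, 13-OTBDPS) | O[C@H]1C[C@@](C)(O[Si](CC)(CC)CC)C(=O)CC/C(C)=C/[C@H]2OC(=O)C(CO[Si](c3ccccc3)(c3ccccc3)C(C)(C)C)=C12
F7 | step 11 | racemic 4-{[(tert-butyldiphenylsilyl)oxy]methyl}-5-oxo-2-(prop-1-yn-1-yl)-2,5-dihydrofuran-3-yl trifluoromethanesulfonate | CC#CC1OC(=O)C(CO[Si](c2ccccc2)(c2ccccc2)C(C)(C)C)=C1OS(=O)(=O)C(F)(F)F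
F8 | step 12 | (5R)-3-{[(tert-butyldiphenylsilyl)oxy]methyl}-5-(prop-1-yn-1-yl)-4-(trimethylstannyl)furan-2(5H)-one | CC#C[C@H]1OC(=O)C(CO[Si](c2ccccc2)(c2ccccc2)C(C)(C)C)=C1[Sn](C)(C)C
F9 | step 12 | (3R)-3-[(triethylsilyl)oxy]-3-{1-[(trimethylsilyl)oxy]cyclopropyl}butanoic acid | OC(=O)C[C@@](C)(O[Si](CC)(CC)CC)C1(O[Si](C)(C)C)CC1
F10 | step 12 | (3R)-3-[(triethylsilyl)oxy]-3-{1-[(trimethylsilyl)oxy]cyclopropyl}butanoyl chloride | ClC(=O)C[C@@](C)(O[Si](CC)(CC)CC)C1(O[Si](C)(C)C)CC1
F11 | step 15 | (E)-C4 triethylsilyl alkene corresponding to 23 | CC[Si](CC)(CC)/C(C)=C/[C@H]1OC(=O)C(CO[Si](c2ccccc2)(c2ccccc2)C(C)(C)C)=C1[C@@H](O)C[C@@](C)(O[Si](CC)(CC)CC)C3(O[Si](C)(C)C)CC3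
F12 | step 4 | (3R)-5-hydroxy-3-methyl-3-[(triethylsilyl)oxy]pentan-2-one | CC(=O)[C@](C)(O[Si](CC)(CC)CC)CCO
F13 | step 4 | (3R)-3-methyl-3-[(triethylsilyl)oxy]-2,5-bis[(trimethylsilyl)oxy]pent-1-ene | C=C(O[Si](C)(C)C)[C@](C)(O[Si](CC)(CC)CC)CCO[Si](C)(C)C
A1 | alternative 1 | trans-fused ten-membered α-methylene-γ-lactone with 8-OTBS and 10-OAc | CC(C)(C)[Si](C)(C)O[C@H]1C[C@@](C)(OC(C)=O)C(=O)CC/C(C)=C/[C@H]2OC(=O)C(=C)[C@H]12
A2 | alternative 2 | (E)-cyclodec-4-ene-1,6-dione with 8-OTBS and 10-OMOM | CC(C)(C)[Si](C)(C)O[C@H]1C[C@@](C)(OCOC)C(=O)CC/C(C)=C/C(=O)C1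
A3 | alternative 3 | ten-membered germacranolide core with free C8 hydroxyl, 10-OTES and 13-OAc | O[C@H]1C[C@@](C)(O[Si](CC)(CC)CC)C(=O)CC/C(C)=C/[C@H]2OC(=O)C(COC(C)=O)=C12
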